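L was the charge that set the two earlier runs apart, so I asked how much D stood at the peak per mM of L charged.

| setting | violet | green | flask |
|---|---|---|---|
| G | 20 mM | 20 mM | 20 mM |
| Q | 20 mM | 20 mM | 20.0 mM |
| L | 56 mM | 88 mM | 40.0 mM |
| remark | run made earlier | run made earlier |  |
| time |  |  | 6.0 min |

| violet: time / min | violet: D / % | green: time / min | green: D / % |
|---|---|---|---|
| 0.833 | 9 | 0.833 | 13 |
| 1.00 | 13 | 1.00 | 17 |
| 1.50 | 19 | 1.50 | 25 |
| 2.00 | 19 | 2.00 | 28 |
| 2.50 | 22 | 2.50 | 31 |
| 4.00 | 20 | 4.00 | 27 |
| 5.00 | 20 | 5.00 | 20 |

(standard deviation of a reading: 2 percentage points)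

* time up to 6.0 min at which D stands highest
* the amount of D, in percent of the G charged, at that time

- the analysis behind the earlier runs scatters by 2 percentage points, standard deviation

The peak readings, 22% in violet and 31% in green, both at 2.50 min, give ratios of D to L charged, both taken in mM, of 0.0786 and 0.0705. I froze their mean, 0.0745, as s, the peak yield on L: mM of D at the peak per mM of L charged. For this flask, with 40.0 mM of L, s gave me 14.9% of the G charged. Green rose faster than violet, 17% against 13% at 1.00 min, so I looked for the flask's peak after 2.50 min.

The forecast said 16% (12.5% to 19%) at 3 min (2 min to 5.5 min), “on a broad maximum”, a higher peak than mine.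

The flask gave 17.8% at 3.44 min, inside both forecast ranges and above my figure.

    G + L → Z (k = 0.903 L mol⁻¹ s⁻¹)
    D → J (k = 0.00319 s⁻¹)
    Z + X → D (k = 0.639 L mol⁻¹ s⁻¹)
    X → E (k = 0.0126 s⁻¹)
    L + Q → X (k = 0.429 L mol⁻¹ s⁻¹)

In this flask s came out at 0.0890, higher than the frozen value, and D then fell to 14.8% by 6.00 min, so watch the fall as well as the peak. A neighbour flask with 16 mM of L tests the same reckoning: s gave 5.96%, but that flask peaked at 4.81%, a yield on L of 0.0602, lower than the frozen value. There L was the limiting reagent: at 6.00 min it stood at 0.262% of its own charge, while 49.0% of the G charged remained.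

(The readings are simulated from invented constants.)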